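**Retrosynthetic overview**

1. The oxolane (O1, C2 aryl, C3 CH2OH, C4 CH2Ar, C5) is cut at C3–C4 and, in the same operation, at the exocyclic CH2–aryl bond of the C4 benzyl group. This leaves the acyclic epoxy allyl ether 5 and the aryl bromide 14, which already carries the whole threo side chain.
2. Enabling feature: C3 and its hydroxymethyl carbon form a masked terminal oxirane, whose strain-releasing homolysis puts a radical on C3. O1–C5–C4–CH2 is an O-allyl group on the C2 benzylic oxygen, so 5-exo closure leaves a primary radical on the CH2 that must bond to ring B.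
3. 5 comes from vanillin (ring A) by vinyl addition, Katsuki–Sharpless kinetic resolution (sets C2) and O-allylation. 14 comes from 4-bromo-2-methoxyphenol (ring B) and vanillin (ring C) by an Evans syn aldol of an aryloxyacetyl imide (sets both side-chain centres, threo).
4. Ring order: rings A, B and C are bought as arenes; the oxazolidinone is a temporary ring, removed in step 8; the oxolane is the only ring built and is closed last, in step 10; step 11 removes four silyl groups.

Key step: step 10

Remark: the target is read as a (2S,3R,4R)-2-aryl-3-(hydroxymethyl)-4-benzyloxolane whose benzyl ring carries a (1R,2R), that is threo, 1-arylpropane-1,3-diol-2-yl ether. The oxirane carbon of 4 and 5 becomes a planar radical in step 10, so only the carbinol configuration of 5 is carried into the target. In the SMILES of 15 and 16 the cyclopentadienyl ligands are drawn σ-bonded.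

**Route**

Step 1
Reactants: 1 vanillin
Product: 2 3-methoxy-4-(triisopropylsilyloxy)benzaldehyde
Conditions: TIPSCl, imidazole, DMF, rt
Reagents that add atoms: triisopropylsilyl chloride, CC(C)[Si](Cl)(C(C)C)C(C)C
Why: Imidazole-promoted silylation of a phenol, the bulky aryl TIPS ether being chosen because it should survive Grignard, NaH, boron enolate and borohydride conditions and leave with fluoride at the end.

Step 2
Reactants: 2 3-methoxy-4-(triisopropylsilyloxy)benzaldehyde
Product: 3 rac-1-[3-methoxy-4-(triisopropylsilyloxy)phenyl]prop-2-en-1-ol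
Conditions: CH2=CHMgBr, THF, −78 to 0 °C; then H2O
Reagents that add atoms: vinylmagnesium bromide, C=C[Mg]Br
Why: Grignard 1,2-addition to the aldehyde should give the racemic allylic alcohol, whose carbinol centre is resolved in the next step.

Step 3
Reactants: 3 rac-1-[3-methoxy-4-(triisopropylsilyloxy)phenyl]prop-2-en-1-ol
Product: 4 (R)-[3-methoxy-4-(triisopropylsilyloxy)phenyl][(S)-oxiran-2-yl]methanol
Conditions: Ti(OiPr)4, D-(−)-DIPT, TBHP (0.6 equiv), 4 Å MS, CH2Cl2, −20 °C
Reagents that add atoms: tert-butyl hydroperoxide, CC(C)(C)OO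
Why: Katsuki–Sharpless kinetic resolution of a secondary allylic alcohol, in which the titanium D-tartrate should epoxidise the (S)-enantiomer of 3 fast and on the face that gives the erythro epoxy alcohol, so that the reagent fixes the carbinol configuration by selection and the oxirane centre by face control, while the (R)-enantiomer of 3 stays behind and is removed by chromatography.

Step 4
Reactants: 4 (R)-[3-methoxy-4-(triisopropylsilyloxy)phenyl][(S)-oxiran-2-yl]methanol
Product: 5 (S)-2-{(R)-(allyloxy)[3-methoxy-4-(triisopropylsilyloxy)phenyl]methyl}oxirane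
Conditions: NaH, allyl bromide, Bu4NI (cat.), THF, 0 °C to rt
Reagents that add atoms: allyl bromide, C=CCBr
Why: Williamson ether synthesis on the sodium alkoxide, in which only the O–H bond reacts so that the carbinol configuration is retained, the aprotic medium and low temperature being meant to keep Payne rearrangement slow.

Step 5
Reactants: 6 4-bromo-2-methoxyphenol
Product: 7 2-(4-bromo-2-methoxyphenoxy)acetic acid
Conditions: ClCH2CO2H, NaOH, H2O, reflux; then HCl
Reagents that add atoms: chloroacetic acid, OC(=O)CCl
Why: Williamson ether synthesis of the phenoxide with chloroacetate in water, the classical aryloxyacetic acid preparation, to which the aryl bromide is inert.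

Step 6
Reactants: 7 2-(4-bromo-2-methoxyphenoxy)acetic acid; 8 (S)-4-benzyloxazolidin-2-one
Product: 10 (S)-4-benzyl-3-[2-(4-bromo-2-methoxyphenoxy)acetyl]oxazolidin-2-one, via mixed pivalic anhydride 9 (not isolated)
Conditions: PivCl, Et3N, THF, −20 °C; then LiCl, 8, −20 °C to rt
Reagents that add atoms: none
Why: N-Acylation of the oxazolidinone through the mixed pivalic anhydride with LiCl activation, the standard one-pot preparation of Evans imides, the auxiliary bringing its own (S) centre.

Step 7
Reactants: 10 (S)-4-benzyl-3-[2-(4-bromo-2-methoxyphenoxy)acetyl]oxazolidin-2-one; 2 3-methoxy-4-(triisopropylsilyloxy)benzaldehyde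
Product: 12 (S)-4-benzyl-3-{(2S,3R)-2-(4-bromo-2-methoxyphenoxy)-3-hydroxy-3-[3-methoxy-4-(triisopropylsilyloxy)phenyl]propanoyl}oxazolidin-2-one, via Z dibutylboron enolate 11 (not isolated)
Conditions: Bu2BOTf, iPr2NEt, CH2Cl2, −78 to 0 °C; then 2, −78 to 0 °C; then pH 7 buffer, MeOH, H2O2, 0 °C
Reagents that add atoms: none
Why: Evans syn aldol reaction, in which soft enolisation gives the Z boron enolate that should add through a Zimmerman–Traxler chair on the face away from the benzyl group of the auxiliary, setting both new centres as the (2S,3R) syn adduct, which is the threo relationship of the side chain.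

Step 8
Reactants: 12 the syn aldol adduct
Product: 13 (1R,2R)-2-(4-bromo-2-methoxyphenoxy)-1-[3-methoxy-4-(triisopropylsilyloxy)phenyl]propane-1,3-diol
Conditions: LiBH4, MeOH (1 equiv), THF, 0 °C
Reagents that add atoms: none
Why: Reductive cleavage of the N-acyl oxazolidinone with LiBH4 should give the primary alcohol and release the auxiliary without touching a stereocentre, the aryl bromide and the aryl silyl ether being inert to borohydride.

Step 9
Reactants: 13 the threo diol
Product: 14 (1R,2R)-2-(4-bromo-2-methoxyphenoxy)-1,3-bis(tert-butyldimethylsilyloxy)-1-[3-methoxy-4-(triisopropylsilyloxy)phenyl]propane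
Conditions: TBSOTf, 2,6-lutidine, CH2Cl2, −78 to 0 °C
Reagents that add atoms: tert-butyldimethylsilyl triflate, CC(C)(C)[Si](C)(C)OS(=O)(=O)C(F)(F)F
Why: Silyl triflate silylation of the primary and the hindered benzylic alcohol under a non-nucleophilic base, with no stereocentre involved.

Step 10
Reactants: 5 the epoxy allyl ether (1.5 equiv); 14 the aryl bromide
Product: 17 [(2S,3R,4R)-4-{4-[(1R,2R)-1,3-bis(tert-butyldimethylsilyloxy)-1-[3-methoxy-4-(triisopropylsilyloxy)phenyl]propan-2-yloxy]-3-methoxybenzyl}-2-[3-methoxy-4-(triisopropylsilyloxy)phenyl]oxolan-3-yl]methanol, via β-titanoxy secondary radical 15 (not isolated), via oxolanylmethyl radical 16 (not isolated)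
Conditions: NiBr2(dme) (10 mol %), 4,4'-di-tert-butyl-2,2'-bipyridine (10 mol %), Cp2TiCl2 (20 mol %), Mn powder, Et3N·HCl, DMPU, rt
Reagents that add atoms: none
Why: Proposed new method: Cp2TiCl (trivalent titanium, made from Cp2TiCl2 and Mn) should open the strained oxirane of 5 homolytically at its substituted carbon to give the C3 radical 15, which closes the ring onto the internal carbon of the O-allyl group; the exocyclic primary radical 16 is then captured by the aryl nickel bromide formed from 14 and zerovalent nickel, reductive elimination makes the CH2–aryl bond, and Et3N·HCl frees the primary alcohol and returns Cp2TiCl2. The closest known reaction types are the titanium/nickel co-catalysed reductive arylation of epoxides with aryl bromides, the stoichiometric Cp2TiCl-mediated cyclisation of epoxy cinnamyl ethers to 2-aryl-3-(hydroxymethyl)-4-benzyloxolanes, and nickel-catalysed radical cyclisation/arylation cascades of haloacetal allyl ethers; merging them on an epoxide is the new element. The one ring closed is the oxolane, by 5-exo-trig radical cyclisation that forms the C3–C4 bond. Both new stereocentres are controlled by the existing C2 centre through a Beckwith–Houk chair transition state: the C2 aryl group sits pseudo-equatorial, which should place the C3 CH2O–Ti arm trans to it, and the 1,5-cis preference of a 1-substituted hexenyl radical should place the C4 CH2 radical cis to that arm, the oxirane stereocentre having been erased at the radical stage. The step needs the radical to cyclise before it meets nickel, the oxirane to open toward C3 and not at its CH2 end, and one diastereomer of the ring to dominate. These are secured by the substrate: the ether oxygen in the tether makes the unimolecular 5-exo closure fast against bimolecular capture at catalytic nickel concentration, the oxirane is terminal so that homolysis gives the secondary radical, and the single C2 stereocentre sits directly beside the radical carbon; the choice of an aryl bromide keeps iodide-type nucleophilic opening out.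

Step 11
Reactants: 17 the tetrasilyl ether
Product: 18 (1R,2R)-1-(4-hydroxy-3-methoxyphenyl)-2-{4-[[(3R,4R,5S)-5-(4-hydroxy-3-methoxyphenyl)-4-(hydroxymethyl)oxolan-3-yl]methyl]-2-methoxyphenoxy}propane-1,3-diol (CNP0158473.2)
Conditions: TBAF, AcOH, THF, 0 °C to rt
Reagents that add atoms: none
Why: Fluoride-induced desilylation of the two aryl and the two alkyl silyl ethers, buffered with AcOH so that the phenoxides are protonated at once and quinone methide formation at the two benzylic positions is avoided, with no stereocentre touched.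

**Compound list**

1 | vanillin | COc1cc(C=O)ccc1O | starting material
2 | 3-methoxy-4-(triisopropylsilyloxy)benzaldehyde | COc1cc(C=O)ccc1O[Si](C(C)C)(C(C)C)C(C)C | intermediate
3 | rac-1-[3-methoxy-4-(triisopropylsilyloxy)phenyl]prop-2-en-1-ol | COc1cc(C(O)C=C)ccc1O[Si](C(C)C)(C(C)C)C(C)C | intermediate
4 | (R)-[3-methoxy-4-(triisopropylsilyloxy)phenyl][(S)-oxiran-2-yl]methanol | COc1cc([C@@H](O)[C@@H]2CO2)ccc1O[Si](C(C)C)(C(C)C)C(C)C | intermediate
5 | (S)-2-{(R)-(allyloxy)[3-methoxy-4-(triisopropylsilyloxy)phenyl]methyl}oxirane | COc1cc([C@@H](OCC=C)[C@@H]2CO2)ccc1O[Si](C(C)C)(C(C)C)C(C)C | intermediate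
6 | 4-bromo-2-methoxyphenol | COc1cc(Br)ccc1O | starting material
7 | 2-(4-bromo-2-methoxyphenoxy)acetic acid | COc1cc(Br)ccc1OCC(=O)O | intermediate
8 | (S)-4-benzyloxazolidin-2-one | O=C1N[C@@H](Cc2ccccc2)CO1 | starting material
9 | 2-(4-bromo-2-methoxyphenoxy)acetic pivalic anhydride (not isolated) | COc1cc(Br)ccc1OCC(=O)OC(=O)C(C)(C)C | intermediate
10 | (S)-4-benzyl-3-[2-(4-bromo-2-methoxyphenoxy)acetyl]oxazolidin-2-one | COc1cc(Br)ccc1OCC(=O)N1C(=O)OC[C@@H]1Cc1ccccc1 | intermediate
11 | Z dibutylboron enolate of 10 (not isolated) | CCCCB(CCCC)O/C(=C\Oc1ccc(Br)cc1OC)N1C(=O)OC[C@@H]1Cc1ccccc1 | intermediate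
12 | (S)-4-benzyl-3-{(2S,3R)-2-(4-bromo-2-methoxyphenoxy)-3-hydroxy-3-[3-methoxy-4-(triisopropylsilyloxy)phenyl]propanoyl}oxazolidin-2-one | COc1cc([C@@H](O)[C@@H](C(=O)N2C(=O)OC[C@@H]2Cc2ccccc2)Oc2ccc(Br)cc2OC)ccc1O[Si](C(C)C)(C(C)C)C(C)C | intermediate
13 | (1R,2R)-2-(4-bromo-2-methoxyphenoxy)-1-[3-methoxy-4-(triisopropylsilyloxy)phenyl]propane-1,3-diol | COc1cc([C@@H](O)[C@@H](CO)Oc2ccc(Br)cc2OC)ccc1O[Si](C(C)C)(C(C)C)C(C)C | intermediate
14 | (1R,2R)-2-(4-bromo-2-methoxyphenoxy)-1,3-bis(tert-butyldimethylsilyloxy)-1-[3-methoxy-4-(triisopropylsilyloxy)phenyl]propane | COc1cc([C@@H](O[Si](C)(C)C(C)(C)C)[C@@H](CO[Si](C)(C)C(C)(C)C)Oc2ccc(Br)cc2OC)ccc1O[Si](C(C)C)(C(C)C)C(C)C | intermediate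
15 | β-titanoxy secondary radical from oxirane opening of 5 (not isolated) | C=CCO[C@H](c1ccc(O[Si](C(C)C)(C(C)C)C(C)C)c(OC)c1)[CH]CO[Ti](Cl)(C1C=CC=C1)C1C=CC=C1 | intermediate
16 | (2S,3R,4R)-oxolan-4-ylmethyl radical after 5-exo closure (not isolated) | [CH2][C@H]1CO[C@H](c2ccc(O[Si](C(C)C)(C(C)C)C(C)C)c(OC)c2)[C@H]1CO[Ti](Cl)(C1C=CC=C1)C1C=CC=C1 | intermediate
17 | tetrasilyl ether of the target (both phenols as TIPS ethers, both side-chain hydroxyls as TBS ethers, oxolane CH2OH free) | COc1cc([C@@H](O[Si](C)(C)C(C)(C)C)[C@@H](CO[Si](C)(C)C(C)(C)C)Oc2ccc(C[C@H]3CO[C@H](c4ccc(O[Si](C(C)C)(C(C)C)C(C)C)c(OC)c4)[C@H]3CO)cc2OC)ccc1O[Si](C(C)C)(C(C)C)C(C)C | intermediate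
18 | (1R,2R)-1-(4-hydroxy-3-methoxyphenyl)-2-{4-[[(3R,4R,5S)-5-(4-hydroxy-3-methoxyphenyl)-4-(hydroxymethyl)oxolan-3-yl]methyl]-2-methoxyphenoxy}propane-1,3-diol | COc1cc([C@@H](O)[C@@H](CO)Oc2ccc(C[C@H]3CO[C@H](c4ccc(O)c(OC)c4)[C@H]3CO)cc2OC)ccc1O | target

**Summary**

Total step count: 11.
Longest linear sequence: 7 steps (6 → 7 → 10 → 12 → 13 → 14 → 17 → 18, steps 5 to 11).

**Steps most likely to fail**

Step 10 (proposed cascade). Three processes may defeat it: coupling of the aryl nickel species with the radical before it has cyclised, reduction of the cyclised radical before it reaches nickel, and nucleophilic opening of the oxirane at its CH2 end. Poor facial selectivity in the ring closure is a further risk. The fallback uses known chemistry only and sets out from 14 and 5. Suzuki–Miyaura vinylation of 14 (potassium vinyltrifluoroborate, PdCl2(dppf), Cs2CO3, THF/H2O, 80 °C) should give the styrene F1. Olefin cross-metathesis of F1 with the allyl ether 5 (second-generation Hoveyda–Grubbs catalyst, CH2Cl2, 40 °C) should give the (E)-cinnamyl ether F2. Stoichiometric Cp2TiCl (from Cp2TiCl2 and Zn, THF, rt; then dilute acid) then opens the oxirane and closes the oxolane onto the styrenyl alkene; the benzylic radical is reduced by a second Cp2TiCl and protonated on work-up. The fallback comes back to the route at 17.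

Step 3. The terminal vinyl group is a slow substrate for the titanium tartrate, and the electron-rich benzylic alcohol may ionise at the Lewis acid, so the resolution may stall or lose selectivity. The fallback sets out from 3. Lipase-catalysed acylation (Novozym 435, vinyl acetate, MTBE, 30 °C) should leave the (S)-alcohol F3 and convert the other enantiomer into the (R)-acetate F4, which is separated. Hydroxyl-directed epoxidation of F3 (VO(acac)2, TBHP, CH2Cl2, 0 °C) should then give 4 as the main, erythro isomer. The threo epimer F5 is removed by chromatography. The fallback comes back to the route at 4.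

Step 4. The sodium alkoxide next to the oxirane may undergo Payne rearrangement or open the oxirane of a second molecule, and the aryl silyl group may migrate to the alkoxide. The fallback works under neutral conditions and sets out from 4. Acylation with allyl chloroformate (pyridine, CH2Cl2, 0 °C) should give the allyl carbonate F6. Zerovalent palladium (Pd(PPh3)4, THF, rt) then brings about decarboxylative allylic etherification of Tsuji–Trost type, in which the π-allyl palladium cation and the alkoxide recombine within the ion pair. The fallback comes back to the route at 5.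

Further compounds
F1 | step 10 | (1R,2R)-1,3-bis(tert-butyldimethylsilyloxy)-2-(2-methoxy-4-vinylphenoxy)-1-[3-methoxy-4-(triisopropylsilyloxy)phenyl]propane | COc1cc([C@@H](O[Si](C)(C)C(C)(C)C)[C@@H](CO[Si](C)(C)C(C)(C)C)Oc2ccc(C=C)cc2OC)ccc1O[Si](C(C)C)(C(C)C)C(C)C
F2 | step 10 | (E)-cinnamyl ether of 4 carrying the protected threo side chain on the cinnamyl ring | COc1cc([C@@H](O[Si](C)(C)C(C)(C)C)[C@@H](CO[Si](C)(C)C(C)(C)C)Oc2ccc(/C=C/CO[C@H](c3ccc(O[Si](C(C)C)(C(C)C)C(C)C)c(OC)c3)[C@@H]3CO3)cc2OC)ccc1O[Si](C(C)C)(C(C)C)C(C)C
F3 | step 3 | (S)-1-[3-methoxy-4-(triisopropylsilyloxy)phenyl]prop-2-en-1-ol | COc1cc([C@@H](O)C=C)ccc1O[Si](C(C)C)(C(C)C)C(C)C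
F4 | step 3 | (R)-1-[3-methoxy-4-(triisopropylsilyloxy)phenyl]prop-2-en-1-yl acetate | COc1cc([C@H](OC(C)=O)C=C)ccc1O[Si](C(C)C)(C(C)C)C(C)C
F5 | step 3 | (R)-[3-methoxy-4-(triisopropylsilyloxy)phenyl][(R)-oxiran-2-yl]methanol | COc1cc([C@@H](O)[C@H]2CO2)ccc1O[Si](C(C)C)(C(C)C)C(C)C
F6 | step 4 | allyl (R)-[3-methoxy-4-(triisopropylsilyloxy)phenyl][(S)-oxiran-2-yl]methyl carbonate | COc1cc([C@@H](OC(=O)OCC=C)[C@@H]2CO2)ccc1O[Si](C(C)C)(C(C)C)C(C)C
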